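I would back eta, and not on your hunch that slow feeding buys selectivity: my argument is a clock.

| flask | starting material | reagent | temperature | remark | time |
|---|---|---|---|---|---|
| amber | 0.10 M | 0.20 M | 30 °C | run made earlier |  |
| green | 0.10 M | 0.13 M | 41 °C | run made earlier |  |
| teal | 0.10 M | 0.30 M | 30 °C | run made earlier |  |
| grey | 0.20 M | 0.20 M | 41 °C | run made earlier |  |
| eta | 0.10 M (fed, over 8.0 h) | 0.200 M |  | the addition at 15 °C, then warmed to 35 °C; the feed brings no volume worth counting | 10 h |
| epsilon | 0.10 M | 0.200 M | 35 °C | everything together at the start | 10 h |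
| alpha | 0.10 M | 0.200 M (fed, over 8.0 h) | 35 °C | all else is in the flask from the start; the feed brings no volume worth counting | 10 h |
| theta | 0.10 M (fed, over 8.0 h) | 0.200 M | 35 °C | all else is in the flask from the start; the feed brings no volume worth counting | 10 h |

| run | time / h | target / % | side product / % | starting material / % |
|---|---|---|---|---|
| amber | 2.00 | 0 | 0 | 99 |
| amber | 4.00 | 1 | 0 | 101 |
| amber | 6.00 | 0 | 0 | 98 |
| amber | 8.00 | 2 | 5 | 96 |
| amber | 10.0 | 1 | 4 | 93 |
| green | 2.50 | 0 | 2 | 99 |
| green | 5.00 | 2 | 5 | 96 |
| green | 8.00 | 2 | 10 | 86 |
| green | 10.0 | 4 | 18 | 79 |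
| green | 12.0 | 7 | 31 | 66 |
| teal | 2.50 | 1 | 0 | 99 |
| teal | 5.00 | 3 | 1 | 97 |
| teal | 8.00 | 5 | 5 | 90 |
| teal | 10.0 | 5 | 6 | 87 |
| teal | 12.0 | 12 | 10 | 79 |
| grey | 2.50 | 1 | 5 | 93 |
| grey | 5.00 | 11 | 29 | 63 |
| grey | 8.00 | 16 | 64 | 18 |
| grey | 10.0 | 18 | 75 | 7 |
| grey | 12.0 | 21 | 77 | 5 |

(each reading ± 1.5 percentage points)

- a species is counted by the starting material in it: one side product counts as two

1. which flask leads in share of target in target plus side product ("all alike" within 1.5 percentage points) (eta / epsilon / alpha / theta / all alike)
2. share of target in target plus side product at the end, eta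
3. share of target in target plus side product at the end, epsilon
4. share of target in target plus side product at the end, alpha
5. share of target in target plus side product at the end, theta

The percentages balance, the runs start slowly, and the share of target in target plus side product looks lower the further a run has gone. Teal reads 75.0 % at 5.00 h and 50.0 % at 8.00 h, and grey, far along, ends at 21.4 %, each reading carrying a scatter of 1.5 percentage points.

So I judge a flask by how far it got, measured against the lag (induction period): the time to fall to about 96 % of the starting material. Amber at 30 °C needs 8.00 h, and green at 41 °C, with c(reagent) 0.13 M, needs 5.00 h. For 35 °C I take the mean, 6.50 h.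

Eta spends its feed at 15 °C, colder than amber, so I count those hours as lost. What I carry is the warm fraction, the time at 35 °C with the whole charge present divided by the lag: 0.308 for eta, about a third. Epsilon has 1.54, so it gets further than eta. I therefore expect eta to stay above 96 % of its starting material, epsilon to fall well below that, and alpha and theta, fed warm, to land between the two. As the share looks lower the further a run has gone, eta, with the smaller warm fraction, should read a higher share than epsilon. I put no figure on it, as amber at 8.00 h reads 2 % target and 5 % side product against a scatter of 1.5 points.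

The forecast says theta leads, with 29 % for eta, 29 % for epsilon, 23 % for alpha and 34 % for theta, holding that “the feeds matter only modestly”.

The flask puts eta first at 59.3 %, against 34.1 % for epsilon, 39.1 % for alpha and 40.4 % for theta.

    starting material + target → side product (k = 3.00 M⁻¹ h⁻¹, Ea = 81.0 kJ mol⁻¹)
    reagent → decomposition product (k = 2.90 × 10⁻⁴ h⁻¹, Ea = 120 kJ mol⁻¹)
    starting material + reagent + by-product → target + 2 by-product (k = 14.0 M⁻² h⁻¹, Ea = 67.0 kJ mol⁻¹)
    starting material + reagent → target + by-product (k = 0.0120 M⁻¹ h⁻¹, Ea = 91.0 kJ mol⁻¹)
    (constants at 35 °C)

At 10.0 h eta still holds 99.0 % of its starting material, with 0.590 % target and 0.404 % side product, so its lead is the share of a barely started flask. The warm fraction of 0.308 placed it short of the lag, while epsilon, at 1.54, is down to 84 %.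

Read eta at 40 h instead and the warm fraction becomes 4.92, far past the lag, so I expect a nearly finished flask. The computed flask holds 2.86 % of its starting material and gives 27.0 %.

(Readings and results were computed for an exercise; scatter was added.)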